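## Structural features

The target is one six-membered carbocycle, a cyclohex-4-en-6-one (ring numbering: C1 tertiary carbinol, C2, C3, C4=C5, C6 ketone), with one exocyclic carbon, C7, on C1. The three contiguous stereocentres C1, C2 and C3 all carry oxygen: the free hydroxyl on C1 is cis to the C2 acetate, and the C2 acetate is trans to the C3 benzoate, which is (1S,2S,3R) in this numbering. Four oxygens are in three different states (free OH at O1, acetate at O2, benzoates at O3 and O7), so the acyl pattern has to be fixed by the order of events and not by selective acylation of a polyol. The molecule is fragile towards base: the γ-benzoyloxy enone can lose its esters by vinylogous elimination and aromatise, vicinal esters can migrate, and the C3–O bond is allylic. The real difficulty is the quaternary carbinol C1, wedged between the ketone, C2 and C7, together with the need to create the enone without disturbing three esters. The key step uses the fact that C3 bears an acyloxy group and is bonded to C4, the β-carbon of the C4=C5–C6=O enone, so a benzoate-stabilised C3 radical can close the ring onto the terminus of a C6 ynone. A second feature is that O1 and O2 are cis, so one ketal can bridge them and hold C6 and C3 on the same side during that closure.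

## Logic of the disconnections

20 to 19: the O2–acetyl bond is cut. The secondary hydroxyl at C2 is far more reactive than the tertiary α-ketol hydroxyl at C1, so no earlier differentiation of O1 and O2 is needed. The forward acetylation must be mild enough not to trigger elimination in the γ-acyloxy enone.

19 to 18: the free cis-diol is reconnected through the two C–O bonds of an isopropylidene ketal. One unit then protects O1 and O2, no silyl ether on the hindered C1 oxygen is needed, and the ketal comes from the starting sugar. The forward hydrolysis must spare two benzoates and the enone.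

18 to 15: the C3–C4 bond is cut, opening the ring to an acyclic ynone whose C3 carries a carboxyl derivative. All three esters, the ketone and both alkene carbons are already in place at ring closure. The forward step must generate radical 16 chemoselectively, close 6-endo and set C3 trans to O2.

15 to 13 and 14: the acyl C–O bond of the redox-active ester is cut. This reduces the problem to a carboxylic acid. The activation has to proceed without base, because 13 carries an ynone and a β-alkoxy group.

13 to 12 to 10: the carboxyl carbon C8 is traced to an aldehyde and then to the C8–C9 glycol of a terminal dioxolane (C8–C9 bond formed in the reverse sense). The acid is thus masked through all organometallic steps. The forward step must open the terminal ketal and leave the internal one intact.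

10 to 9 to 7 and 8: the C5–C6 bond is cut. Both alkyne carbons come from 8 and add to an aldehyde that has no α-hydrogen. The addition must spare two benzoates, and the C6 carbinol configuration is irrelevant because it is oxidised.

7 to 5: the C6 carbonyl is traced to a C6=CH2 alkene. The alkene is an inert mask for the aldehyde while the hydroxyls are acylated. The forward step is an ozonolysis in the presence of esters and ketals.

5 to 4: the two benzoyl C–O bonds at O3 and O7 are cut. Both hydroxyls are free at the same time and are the only free hydroxyls, so one operation fixes the benzoate pattern of the target.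

4 to 3: the C6=CH2 double bond is cut back to a lactol. Olefination opens the furanose and frees O3, which was the ring oxygen. The forward step must tolerate a β-hydroxy aldehyde.

3 to 1 and 2: the C1–C7 bond is cut. The quaternary centre arises by hydroxymethylation α to the masked aldehyde of a cheap sugar ketal, whose C3 and C4 already carry the configurations needed at C2 and C3. The aldol must deliver C7 to the face that leaves O1 cis to O2.

## Other disconnections considered

Alternative 1: The cut is C1–C6. In the forward sense a triazolium-derived carbene converts the C6 aldehyde of the open-chain keto-aldehyde A1 into its Breslow intermediate, which adds to the C1 ketone and gives the α-ketol A2.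
- In its favour: this crossed aldehyde–ketone benzoin closure to six-membered tertiary α-ketols is an established reaction class. It installs the C1 hydroxyl and the C6 ketone in one event, needs no protecting group on O1 and is catalytic and metal-free.
- Against it here: C1 is created during ring closure, so its configuration depends on the facial selectivity of attack on a ketone in a ring that becomes trans-fused to a dioxolane. The trans-fused ketal of A2 is strained. The β-silyloxy aldehyde of A1 is prone to base-induced elimination under carbene conditions. After closure the enone must still be made by eliminating the C4 silyloxy group, the benzyl-type ether at O7 exchanged for a benzoate, the ketal removed, and O2 and O3 of a trans-diol told apart by selective acylation.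
- Comparison: on structure the two plans are equal, since each forms one ring bond and one stereocentre, but the chosen plan has C1 fixed beforehand and the enone and acyl pattern complete at closure. On mechanism the alternative is the better, because its polar ring closure has direct precedent and the radical closure has not. On step economy it is the worse, with about five operations after ring closure against two.

Alternative 2: The cuts are C1–C6 and C4–C5. In the forward sense furfuryl benzoate A3 and 2-bromoacrolein A4 combine in a [4+2] cycloaddition under a chiral oxazaborolidine Lewis acid to give the oxanorbornene A5.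
- In its favour: two C–C bonds and the ring are made from achiral, cheap components in one step, with C1 set by the catalyst. The furan oxygen becomes O1 and the C7 benzoate is present from the start. A later β-elimination of the oxygen bridge from a C6 ketone would unveil the enone and the free C1 hydroxyl together. In convergence and bonds formed per step this is the better plan.
- Against it here: 2-substituted furans are sluggish and reversible dienes, and regiochemistry and exo selectivity must both be correct. The bromo-aldehyde has to be degraded to the C6 ketone with loss of a carbon. The C2=C3 alkene must be oxygenated before the bridge is opened, because opening first would leave a dimerisation-prone dienone. Exo-face reagents deliver both new oxygens cis to the bridge, so C3 would have to be inverted and O2 and O3 differentiated on a strained bicycle.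
- Comparison: on structure the alternative builds more in one step but leaves C2, C3 and the whole acyl pattern for later, whereas the chosen plan carries them into the closure. On mechanism the alternative is the better, as a concerted, catalytic asymmetric cycloaddition of a known class. On step economy it is at best equal: A5 is reached in two steps, but the sequence after it is long.

Alternative 3: No ring C–C bond is cut; the cuts are C2–O and C3–O of an oxirane on a ring obtained by Birch-type dearomatisation. In the forward sense the achiral dienol A6 is epoxidised at one of its two enantiotopic alkenes, syn to the hydroxyl, by Ti(OiPr)4, a dialkyl tartrate and tert-butyl hydroperoxide to give the epoxy alcohol A7.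
- In its favour: the carbocycle is obtained without a ring-forming step. One catalytic step fixes C1 and C2, and anti opening of the oxirane at C3 by benzoate would set C3 and differentiate O2 from O3 at once. No protecting group on O1 is required. In step count this is the better plan.
- Against it here: A6 is a tertiary, bis-allylic carbinol. Tertiary allylic alcohols are poor substrates for the titanium–tartrate system, and a cyclohexa-2,5-dienol is prone to ionisation and rearomatisation under Lewis acids. The remaining C5=C6/C4H2 unit must be transposed oxidatively into the C4=C5–C6=O enone next to the quaternary centre, for example by an ene-type oxygenation and dehydration. The oxirane must open regioselectively at C3.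
- Comparison: on structure the alternative addresses the stereotriad directly and leaves the enone to the end, whereas the chosen plan forms the enone in the ring closure. On mechanism the two are about equal in uncertainty, since the reagent-controlled group selection is established in kind but not for this substrate class. On step economy the alternative is the better, at roughly eight or nine steps, provided the desymmetrisation works.

Key step: step 10

Remarks on the chemistry:
- Locants C1–C7 are those of the target ring throughout. C8 and C9 are the two sugar carbons beyond C3 (sugar C5 and C6); C9 leaves as formaldehyde in step 7 and C8 as CO2 in step 10.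
- Assumption: 2,3:5,6-di-O-isopropylidene-α-D-mannofuranose (1) is purchased; it is also one step from D-mannose and acetone.
- Choice of chirality source: an entry from tartaric acid was weighed and set aside, because C1 would then have to be created by addition to an acyclic α,α'-dioxygenated ketone with uncertain facial control and O2 and O3 would need late differentiation. In 1 the sugar carbons C2, C3 and C4 map onto C1, C2 and C3 with the required configurations.
- Precursor design: O1 and O2 are carried through the ring closure as one isopropylidene ketal and not as a silyl ether and an acetate. This keeps C6 and C3 cis on a five-membered ring, removes an acetate leaving group β to the radical centre, and avoids silylating the hindered C1 oxygen. The carbon skeleton, the phthalimide ester and the bond formed in the key step are unchanged.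

## Steps

Step 1
Reactants: 1 2,3:5,6-di-O-isopropylidene-α-D-mannofuranose; 2 formaldehyde
Product: 3 2-C-(hydroxymethyl)-2,3:5,6-di-O-isopropylidene-D-mannofuranose (lactol; both anomers)
Conditions: 37% aq. CH2O, K2CO3, MeOH, 65 °C
Reagents that add atoms: formaldehyde 2, C=O
Why: Crossed aldol (hydroxymethylation) of the ring-opened aldehyde, a known reaction of this lactol. Formaldehyde attacks the enolate anti to the C3 side chain on the dioxolane, and only the isomer whose formyl group is cis to that chain can re-close to the cis-fused lactol, so C1 is set with O1 cis to O2.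

Step 2
Reactants: 3 2-C-(hydroxymethyl)-2,3:5,6-di-O-isopropylidene-D-mannofuranose
Product: 4 1,2-dideoxy-3-C-(hydroxymethyl)-3,4:6,7-di-O-isopropylidene-D-manno-hept-1-enitol
Conditions: Ph3PCH3Br, KOtBu (excess), THF, 0 °C to rt
Reagents that add atoms: methyltriphenylphosphonium bromide, C[P+](c1ccccc1)(c1ccccc1)c1ccccc1.[Br-]
Why: Wittig methylenation of the lactol through its open-chain aldehyde. It masks C6 as an alkene and frees O3 (the former ring oxygen) next to the C7 hydroxyl; no stereocentre is touched.

Step 3
Reactants: 4 1,2-dideoxy-3-C-(hydroxymethyl)-3,4:6,7-di-O-isopropylidene-D-manno-hept-1-enitol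
Product: 5 5-O-benzoyl-3-C-(benzoyloxymethyl)-1,2-dideoxy-3,4:6,7-di-O-isopropylidene-D-manno-hept-1-enitol
Conditions: BzCl, pyridine, DMAP (cat.), CH2Cl2, 0 °C to rt
Reagents that add atoms: benzoyl chloride, O=C(Cl)c1ccccc1
Why: DMAP-catalysed O-acylation of the only two free hydroxyls (primary at C7, secondary at C3). This fixes both benzoates of the target in one operation while O1 and O2 stay in the ketal.

Step 4
Reactants: 5 5-O-benzoyl-3-C-(benzoyloxymethyl)-1,2-dideoxy-3,4:6,7-di-O-isopropylidene-D-manno-hept-1-enitol
Product: 7 4-O-benzoyl-2-C-(benzoyloxymethyl)-2,3:5,6-di-O-isopropylidene-aldehydo-D-mannose, via ozonide 6 (not isolated)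
Conditions: O3, CH2Cl2, −78 °C; then Me2S, −78 °C to rt
Reagents that add atoms: ozone, O=[O+][O-]
Why: Ozonolysis of the monosubstituted alkene with reductive work-up returns the C6 aldehyde. The aldehyde has no α-hydrogen, so it can neither epimerise nor eliminate; esters and ketals are inert to ozone.

Step 5
Reactants: 7 4-O-benzoyl-2-C-(benzoyloxymethyl)-2,3:5,6-di-O-isopropylidene-aldehydo-D-mannose; 8 ethynylmagnesium bromide
Product: 9 6-O-benzoyl-4-C-(benzoyloxymethyl)-1,2-dideoxy-4,5:7,8-di-O-isopropylidene-D-manno-oct-1-ynitol (both C3 epimers of this name; that carbon is ring C6)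
Conditions: HC≡CMgBr (0.5 M in THF), THF, −78 to −40 °C; AcOH quench at −78 °C
Reagents that add atoms: ethynylmagnesium bromide 8, C#C[Mg]Br
Why: 1,2-Addition of an alkynyl Grignard reagent to the aldehyde, which is far more electrophilic than the benzoates at low temperature. The new carbinol configuration is irrelevant because it is oxidised next, and the cold acidic quench limits 1,3-benzoyl transfer to the alkoxide.

Step 6
Reactants: 9 6-O-benzoyl-4-C-(benzoyloxymethyl)-1,2-dideoxy-4,5:7,8-di-O-isopropylidene-D-manno-oct-1-ynitol
Product: 10 6-O-benzoyl-4-C-(benzoyloxymethyl)-1,2-dideoxy-4,5:7,8-di-O-isopropylidene-D-manno-oct-1-yn-3-ulose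
Conditions: Dess–Martin periodinane, CH2Cl2, 0 °C to rt
Reagents that add atoms: none
Why: Dess–Martin oxidation of the secondary propargylic alcohol under neutral, amine-free conditions gives the terminal ynone. Both carbinol epimers converge, and no hydroxyl is free to add to the ynone.

Step 7
Reactants: 10 6-O-benzoyl-4-C-(benzoyloxymethyl)-1,2-dideoxy-4,5:7,8-di-O-isopropylidene-D-manno-oct-1-yn-3-ulose
Product: 12 (2S)-2-(benzoyloxy)-2-[(4S,5S)-5-(benzoyloxymethyl)-2,2-dimethyl-5-(prop-2-ynoyl)-1,3-dioxolan-4-yl]acetaldehyde, via diol 11 (not isolated)
Conditions: H5IO6, EtOAc, rt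
Reagents that add atoms: none
Why: Periodic acid hydrolyses the terminal dioxolane and cleaves the liberated 8,9-glycol in one pot. The internal dioxolane is more hindered and is deactivated by the adjacent ynone carbonyl, so it should survive; the ynone is inert to periodate.

Step 8
Reactants: 12 (2S)-2-(benzoyloxy)-2-[(4S,5S)-5-(benzoyloxymethyl)-2,2-dimethyl-5-(prop-2-ynoyl)-1,3-dioxolan-4-yl]acetaldehyde
Product: 13 (2S)-2-(benzoyloxy)-2-[(4S,5S)-5-(benzoyloxymethyl)-2,2-dimethyl-5-(prop-2-ynoyl)-1,3-dioxolan-4-yl]acetic acid
Conditions: NaClO2, NaH2PO4, 2-methyl-2-butene, t-BuOH/H2O, 0 °C to rt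
Reagents that add atoms: sodium chlorite, [Na+].[O-]Cl=O
Why: Pinnick oxidation at about pH 4 converts the α-benzoyloxy aldehyde to the acid without base, so β-elimination of O2 and addition to the ynone are avoided. Any epimerisation at C3 is without consequence because C3 becomes planar in step 10.

Step 9
Reactants: 13 (2S)-2-(benzoyloxy)-2-[(4S,5S)-5-(benzoyloxymethyl)-2,2-dimethyl-5-(prop-2-ynoyl)-1,3-dioxolan-4-yl]acetic acid; 14 N-hydroxyphthalimide
Product: 15 1,3-dioxoisoindolin-2-yl (2S)-2-(benzoyloxy)-2-[(4S,5S)-5-(benzoyloxymethyl)-2,2-dimethyl-5-(prop-2-ynoyl)-1,3-dioxolan-4-yl]acetate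
Conditions: N-hydroxyphthalimide, DIC, CH2Cl2, 0 °C to rt (no amine)
Reagents that add atoms: N-hydroxyphthalimide 14, ON1C(=O)c2ccccc2C1=O
Why: Carbodiimide esterification; the acidic N–OH component needs no nucleophilic catalyst. Leaving out amines avoids conjugate addition to the ynone and β-elimination in the activated ester.

Step 10
Reactants: 15 1,3-dioxoisoindolin-2-yl (2S)-2-(benzoyloxy)-2-[(4S,5S)-5-(benzoyloxymethyl)-2,2-dimethyl-5-(prop-2-ynoyl)-1,3-dioxolan-4-yl]acetate
Product: 18 1,2-O-isopropylidenezeylenone [(1S,2S,3R)-3-benzoyloxy-1-(benzoyloxymethyl)-1,2-(isopropylidenedioxy)cyclohex-4-en-6-one in ring numbering], via C3 radical 16 (not isolated), via vinyl radical 17 (not isolated)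
Conditions: undivided cell, reticulated vitreous carbon cathode, Zn anode, controlled potential (about −1.3 V vs Ag/AgCl), nBu4NPF6 (0.1 M), AcOH (3 equiv), DMF, 5 mM, rt, 2.0–2.2 F/mol
Reagents that add atoms: none
Why: Proposed new method: one-electron reduction of the phthalimide ester at the cathode gives a radical anion that fragments at the N–O bond and loses CO2, leaving the planar α-benzoyloxy radical 16, so either C3 epimer of 15 would converge; the closest known reaction types are the electroreductive decarboxylative Giese addition of N-acyloxyphthalimides and the 6-endo cyclisation of alkyl radicals onto vinyl ketones. The nucleophilic radical adds to C4, the β-terminus of the ynone, and closes the cyclohexenone ring in the 6-endo-dig mode, whereas 5-exo attack at C5 is polarity-mismatched and would lead to an unstabilised exocyclic vinyl radical on a strained bicyclo[3.3.0] frame. The cis-dioxolane holds C6 and C3 on the same face of a five-membered ring, which brings C3 and C4 within reach and leaves no β-leaving group better than an alkoxide next to the radical. The α-keto vinyl radical 17 is reduced further at the working potential and protonated by AcOH (or abstracts hydrogen from the solvent), giving the ring-constrained cis enone. C3 is the only new stereocentre: in the half-chair transition state C7 is equatorial, the C2–O bond lies anti to the forming bond and the benzoate takes the pseudo-equatorial site next to C2–H, which places C3–O trans to C2–O. The step needs reduction of the imide ester in preference to the ynone and to the product enone, which the lower reduction potential expected for the phthalimide ester and potentiostatic control should secure. High dilution disfavours intermolecular addition, and AcOH keeps the released phthalimide protonated so that it cannot add to the ynone.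

Step 11
Reactants: 18 1,2-O-isopropylidenezeylenone
Product: 19 zeylenone, [(1S,5R,6S)-5-(benzoyloxy)-1,6-dihydroxy-2-oxocyclohex-3-en-1-yl]methyl benzoate
Conditions: TFA/H2O (9:1), CH2Cl2, 0 °C to rt
Reagents that add atoms: none
Why: Acid-catalysed hydrolysis of the cis-fused isopropylidene ketal. Benzoates, the allylic C3–O bond and the enone tolerate aqueous acid, and the absence of base protects the γ-acyloxy enone from elimination.

Step 12
Reactants: 19 zeylenone
Product: 20 2-O-acetylzeylenone, [(1S,5R,6S)-6-acetoxy-5-(benzoyloxy)-1-hydroxy-2-oxocyclohex-3-en-1-yl]methyl benzoate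
Conditions: Ac2O, pyridine, CH2Cl2, 0 °C to rt
Reagents that add atoms: acetic anhydride, CC(=O)OC(C)=O
Why: Acylation of the secondary C2 hydroxyl in preference to the tertiary α-ketol hydroxyl at C1, which does not react with Ac2O/pyridine without forcing. Pyridine is too weak a base to deprotonate C3, so the ester pattern stays intact.

## Compound list

1 | 2,3:5,6-di-O-isopropylidene-α-D-mannofuranose | O[C@H]1O[C@H]([C@H]2COC(C)(C)O2)[C@@H]2OC(C)(C)O[C@H]12 | starting material
2 | formaldehyde | C=O | starting material
3 | 2-C-(hydroxymethyl)-2,3:5,6-di-O-isopropylidene-D-mannofuranose (anomers) | OC1O[C@H]([C@H]2COC(C)(C)O2)[C@@H]2OC(C)(C)O[C@]12CO | intermediate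
4 | 1,2-dideoxy-3-C-(hydroxymethyl)-3,4:6,7-di-O-isopropylidene-D-manno-hept-1-enitol | C=C[C@@]1(CO)OC(C)(C)O[C@H]1[C@H](O)[C@H]2COC(C)(C)O2 | intermediate
5 | 5-O-benzoyl-3-C-(benzoyloxymethyl)-1,2-dideoxy-3,4:6,7-di-O-isopropylidene-D-manno-hept-1-enitol | C=C[C@@]1(COC(=O)c2ccccc2)OC(C)(C)O[C@H]1[C@H](OC(=O)c3ccccc3)[C@H]4COC(C)(C)O4 | intermediate
6 | secondary ozonide (1,2,4-trioxolane) of 5 | O1OC(OC1)[C@@]2(COC(=O)c3ccccc3)OC(C)(C)O[C@H]2[C@H](OC(=O)c4ccccc4)[C@H]5COC(C)(C)O5 | intermediate
7 | 4-O-benzoyl-2-C-(benzoyloxymethyl)-2,3:5,6-di-O-isopropylidene-aldehydo-D-mannose | O=C[C@@]1(COC(=O)c2ccccc2)OC(C)(C)O[C@H]1[C@H](OC(=O)c3ccccc3)[C@H]4COC(C)(C)O4 | intermediate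
8 | ethynylmagnesium bromide | C#C[Mg]Br | starting material
9 | 6-O-benzoyl-4-C-(benzoyloxymethyl)-1,2-dideoxy-4,5:7,8-di-O-isopropylidene-D-manno-oct-1-ynitol (both C3 epimers) | C#CC(O)[C@@]1(COC(=O)c2ccccc2)OC(C)(C)O[C@H]1[C@H](OC(=O)c3ccccc3)[C@H]4COC(C)(C)O4 | intermediate
10 | 6-O-benzoyl-4-C-(benzoyloxymethyl)-1,2-dideoxy-4,5:7,8-di-O-isopropylidene-D-manno-oct-1-yn-3-ulose | C#CC(=O)[C@@]1(COC(=O)c2ccccc2)OC(C)(C)O[C@H]1[C@H](OC(=O)c3ccccc3)[C@H]4COC(C)(C)O4 | intermediate
11 | 6-O-benzoyl-4-C-(benzoyloxymethyl)-1,2-dideoxy-4,5-O-isopropylidene-D-manno-oct-1-yn-3-ulose (8,9-diol) | C#CC(=O)[C@@]1(COC(=O)c2ccccc2)OC(C)(C)O[C@H]1[C@H](OC(=O)c3ccccc3)[C@H](O)CO | intermediate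
12 | (2S)-2-(benzoyloxy)-2-[(4S,5S)-5-(benzoyloxymethyl)-2,2-dimethyl-5-(prop-2-ynoyl)-1,3-dioxolan-4-yl]acetaldehyde | C#CC(=O)[C@@]1(COC(=O)c2ccccc2)OC(C)(C)O[C@H]1[C@H](OC(=O)c3ccccc3)C=O | intermediate
13 | (2S)-2-(benzoyloxy)-2-[(4S,5S)-5-(benzoyloxymethyl)-2,2-dimethyl-5-(prop-2-ynoyl)-1,3-dioxolan-4-yl]acetic acid | C#CC(=O)[C@@]1(COC(=O)c2ccccc2)OC(C)(C)O[C@H]1[C@H](OC(=O)c3ccccc3)C(=O)O | intermediate
14 | N-hydroxyphthalimide | ON1C(=O)c2ccccc2C1=O | starting material
15 | 1,3-dioxoisoindolin-2-yl (2S)-2-(benzoyloxy)-2-[(4S,5S)-5-(benzoyloxymethyl)-2,2-dimethyl-5-(prop-2-ynoyl)-1,3-dioxolan-4-yl]acetate | C#CC(=O)[C@@]1(COC(=O)c2ccccc2)OC(C)(C)O[C@H]1[C@H](OC(=O)c3ccccc3)C(=O)ON4C(=O)c5ccccc5C4=O | intermediate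
16 | C3 radical (α-benzoyloxy radical after loss of CO2 and phthalimide anion) | C#CC(=O)[C@@]1(COC(=O)c2ccccc2)OC(C)(C)O[C@H]1[CH]OC(=O)c3ccccc3 | intermediate
17 | cyclised α-keto vinyl radical (radical at C5) | CC1(C)O[C@H]2[C@H](OC(=O)c3ccccc3)C=[C]C(=O)[C@]2(O1)COC(=O)c1ccccc1 | intermediate
18 | 1,2-O-isopropylidenezeylenone | CC1(C)O[C@H]2[C@H](OC(=O)c3ccccc3)C=CC(=O)[C@]2(O1)COC(=O)c1ccccc1 | intermediate
19 | zeylenone, [(1S,5R,6S)-5-(benzoyloxy)-1,6-dihydroxy-2-oxocyclohex-3-en-1-yl]methyl benzoate | O[C@H]1[C@H](OC(=O)c2ccccc2)C=CC(=O)[C@]1(O)COC(=O)c1ccccc1 | intermediate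
20 | 2-O-acetylzeylenone, [(1S,5R,6S)-6-acetoxy-5-(benzoyloxy)-1-hydroxy-2-oxocyclohex-3-en-1-yl]methyl benzoate | CC(=O)O[C@H]1[C@H](OC(=O)c2ccccc2)C=CC(=O)[C@]1(O)COC(=O)c1ccccc1 | target

## Step count and least certain steps

Total step count: 12. Longest linear sequence: 12 steps, from 1 to 20.

Step 10 (proposed new method).
- What may go wrong: competing reduction of the ynone or of the product enone, with loss of benzoate; hydrogen capture by 16 before it cyclises; closure in the 5-exo mode; poor facial selectivity at C3.
- Fallback: it sets out from aldehyde 7 and comes back at 18 by ring-closing metathesis, which keeps the sugar-derived C3 configuration and uses sugar C8 as ring C4.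
 - Addition of vinylmagnesium bromide at −78 °C would give the allylic alcohols F1.
 - TBSOTf and 2,6-lutidine would give the silyl ethers F2.
 - Aqueous AcOH would open the terminal ketal to the 8,9-diol F3.
 - I2, PPh3 and imidazole in hot toluene (Garegg–Samuelsson olefination) would give the 1,7-diene F4.
 - The second-generation Grubbs catalyst RuCl2(=CHPh)(PCy3)(H2IMes) in CH2Cl2 would close the cyclohexene silyl ethers F5.
 - HF·pyridine would free the cyclohexenols F6, and Dess–Martin oxidation would give 18.

Step 7.
- What may go wrong: loss of the internal ketal under the acidic conditions, followed by cyclisation of the freed C2 hydroxyl onto the ynone or cleavage of the C1–C2 glycol; acid-promoted hydration of the ynone.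
- Fallback: it sets out from 5 and comes back at 11, so that the ynone never meets acid hydrolysis.
 - Mild aqueous AcOH would give the 8,9-diol F10.
 - TESCl and imidazole would give the bis(triethylsilyl) ether F11.
 - Ozonolysis through the ozonide F12 would give the aldehyde F13.
 - Ethynyl addition as in step 5 would give the propargylic alcohols F14, and Dess–Martin oxidation the ynone F15.
 - Aqueous HF in MeCN would release diol 11, which NaIO4 in buffered THF/H2O cleaves to 12 under neutral conditions.

Step 5.
- What may go wrong: transfer of the C7 benzoyl group to the new magnesium alkoxide, or attack of the Grignard reagent on an ester if the hindered aldehyde reacts slowly.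
- Fallback: it sets out from 7 and comes back at 9. Zinc-mediated alkynylation under amine base (trimethylsilylacetylene, Zn(OTf)2, Et3N, toluene, rt) would give the C-silylated propargylic alcohols F9 without a basic alkoxide. nBu4NF buffered with AcOH would then remove the silyl group to give 9.

Step 2.
- What may go wrong: retro-aldol fragmentation of the β-alkoxide aldehyde with loss of formaldehyde before olefination, which would erase C7.
- Fallback: it sets out from 3 and comes back at 4. TBDPSCl and imidazole would silylate the primary C7 hydroxyl selectively to give the silyl lactol F7, Wittig methylenation would give the silyl alkene F8, and nBu4NF would release 4.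

## Further compounds

F1 | step 10 | allylic alcohols from vinyl addition to 7 (both C6 epimers) | C=CC(O)[C@@]1(COC(=O)c2ccccc2)OC(C)(C)O[C@H]1[C@H](OC(=O)c3ccccc3)[C@H]4COC(C)(C)O4
F2 | step 10 | tert-butyldimethylsilyl ethers of F1 | C=CC(O[Si](C)(C)C(C)(C)C)[C@@]1(COC(=O)c2ccccc2)OC(C)(C)O[C@H]1[C@H](OC(=O)c3ccccc3)[C@H]4COC(C)(C)O4
F3 | step 10 | 8,9-diol of F2 | C=CC(O[Si](C)(C)C(C)(C)C)[C@@]1(COC(=O)c2ccccc2)OC(C)(C)O[C@H]1[C@H](OC(=O)c3ccccc3)[C@H](O)CO
F4 | step 10 | 1,7-diene (C3 vinyl and C6 vinyl) | C=CC(O[Si](C)(C)C(C)(C)C)[C@@]1(COC(=O)c2ccccc2)OC(C)(C)O[C@H]1[C@H](OC(=O)c3ccccc3)C=C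
F5 | step 10 | cyclohexene silyl ethers from ring-closing metathesis | CC1(C)O[C@H]2[C@H](OC(=O)c3ccccc3)C=CC(O[Si](C)(C)C(C)(C)C)[C@]2(O1)COC(=O)c1ccccc1
F6 | step 10 | cyclohexenols (C6 carbinols of 18) | CC1(C)O[C@H]2[C@H](OC(=O)c3ccccc3)C=CC(O)[C@]2(O1)COC(=O)c1ccccc1
F7 | step 2 | 2-C-[(tert-butyldiphenylsilyloxy)methyl]-2,3:5,6-di-O-isopropylidene-D-mannofuranose | OC1O[C@H]([C@H]2COC(C)(C)O2)[C@@H]2OC(C)(C)O[C@]12CO[Si](c1ccccc1)(c1ccccc1)C(C)(C)C
F8 | step 2 | 7-O-tert-butyldiphenylsilyl ether of 4 | C=C[C@@]1(CO[Si](c2ccccc2)(c2ccccc2)C(C)(C)C)OC(C)(C)O[C@H]1[C@H](O)[C@H]3COC(C)(C)O3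
F9 | step 5 | C-trimethylsilyl derivative of 9 (both carbinol epimers) | C[Si](C)(C)C#CC(O)[C@@]1(COC(=O)c2ccccc2)OC(C)(C)O[C@H]1[C@H](OC(=O)c3ccccc3)[C@H]4COC(C)(C)O4
F10 | step 7 | 8,9-diol of 5 | C=C[C@@]1(COC(=O)c2ccccc2)OC(C)(C)O[C@H]1[C@H](OC(=O)c3ccccc3)[C@H](O)CO
F11 | step 7 | 8,9-bis(triethylsilyl) ether of F10 | C=C[C@@]1(COC(=O)c2ccccc2)OC(C)(C)O[C@H]1[C@H](OC(=O)c3ccccc3)[C@H](O[Si](CC)(CC)CC)CO[Si](CC)(CC)CC
F12 | step 7 | secondary ozonide of F11 | O1OC(OC1)[C@@]2(COC(=O)c3ccccc3)OC(C)(C)O[C@H]2[C@H](OC(=O)c4ccccc4)[C@H](O[Si](CC)(CC)CC)CO[Si](CC)(CC)CC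
F13 | step 7 | C6 aldehyde with 8,9-bis(triethylsilyl) ether | O=C[C@@]1(COC(=O)c2ccccc2)OC(C)(C)O[C@H]1[C@H](OC(=O)c3ccccc3)[C@H](O[Si](CC)(CC)CC)CO[Si](CC)(CC)CC
F14 | step 7 | propargylic alcohols with 8,9-bis(triethylsilyl) ether | C#CC(O)[C@@]1(COC(=O)c2ccccc2)OC(C)(C)O[C@H]1[C@H](OC(=O)c3ccccc3)[C@H](O[Si](CC)(CC)CC)CO[Si](CC)(CC)CC
F15 | step 7 | ynone with 8,9-bis(triethylsilyl) ether | C#CC(=O)[C@@]1(COC(=O)c2ccccc2)OC(C)(C)O[C@H]1[C@H](OC(=O)c3ccccc3)[C@H](O[Si](CC)(CC)CC)CO[Si](CC)(CC)CC
A1 | alternative 1 | open-chain keto-aldehyde (C6 aldehyde, C4 silyl ether, C2/C3 trans-isopropylidene ketal, C1 ketone with C7H2O-4-methoxybenzyl) | O=CC[C@H](O[Si](C)(C)C(C)(C)C)[C@H]1OC(C)(C)O[C@@H]1C(=O)COCc1ccc(OC)cc1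
A2 | alternative 1 | protected 2-hydroxy-2-(alkoxymethyl)-3,4-trans-dioxy-5-silyloxycyclohexanone | O=C1C[C@H](O[Si](C)(C)C(C)(C)C)[C@H]2OC(C)(C)O[C@@H]2[C@@]1(O)COCc1ccc(OC)cc1
A3 | alternative 2 | furfuryl benzoate | O=C(OCc1ccco1)c1ccccc1
A4 | alternative 2 | 2-bromoacrolein | C=C(Br)C=O
A5 | alternative 2 | 1-(benzoyloxymethyl)-2-endo-bromo-7-oxabicyclo[2.2.1]hept-5-ene-2-exo-carbaldehyde | O=C[C@]1(Br)C[C@H]2C=C[C@]1(COC(=O)c1ccccc1)O2
A6 | alternative 3 | 1-(benzoyloxymethyl)cyclohexa-2,5-dien-1-ol | OC1(COC(=O)c2ccccc2)C=CCC=C1
A7 | alternative 3 | syn-2,3-epoxy-1-(benzoyloxymethyl)cyclohex-5-en-1-ol | O[C@]1(COC(=O)c2ccccc2)C=CC[C@@H]2O[C@H]12
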